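Tuesday's run, which is the asked flask followed so far, levels off with starting material still at 84.5%, so I ask what ended it.

| flask | starting material | second substrate | reagent | free catalyst | impurity | temperature | remark | time |
|---|---|---|---|---|---|---|---|---|
| Tuesday's | 0.30 M | 0.15 M | 0.24 M | 0.15 mM | 36 µM | 80 °C | the very flask that is asked about, followed so far |  |
| Sunday's | 0.30 M | 0.15 M | 0.24 M | 0.15 mM | 36 µM | 65 °C | run made earlier |  |
| flask | 0.30 M | 0.150 M | 0.240 M | 0.15 mM | 36 µM | 80 °C |  | 8.0 d |

| run | time / h | target / % | starting material / % |
|---|---|---|---|
| Tuesday's | 15.0 | 6.1 | 92.3 |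
| Tuesday's | 50.0 | 12.1 | 87.2 |
| Tuesday's | 96.0 | 15.2 | 85.4 |
| Tuesday's | 144 | 14.8 | 84.9 |
| Tuesday's | 192 | 15.4 | 84.5 |
| Sunday's | 30.0 | 9.3 | 89.8 |
| Sunday's | 96.0 | 19.9 | 79.2 |
| Sunday's | 192 | 26.5 | 73.6 |
| Sunday's | 288 | 28.7 | 70.7 |
| Sunday's | 360 | 30.0 | 70.4 |

(each reading ± 0.5 percentage points)

- south-east: at 8.0 d raise the temperature by 10 K, then wait 8.0 d
- south-west: at 8.0 d take out 90% of the target then present, then wait 8.0 d
- north-west: at 8.0 d add reagent, 100% of the amount charged, then wait 8.0 d
- east: change nothing and wait 8.0 d more
- west: at 8.0 d add free catalyst, 100% of the amount charged, then wait 8.0 d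

- removed target is counted in
- additions bring no volume worth counting

1. target, in percent of the starting material first charged, at 8.0 d
2. which option adds most target ("none" when 2 percentage points or less is all one gets) (south-east / south-west / north-west / east / west / none)
3. target present, with what was taken out counted in, in percent of the starting material first charged, after north-west
4. target present, with what was taken out counted in, in percent of the starting material first charged, after west

I begin with the balance of the reagent, which is charged below the starting material and so is the limiting reagent of that pair. Counting one reagent per target, its charge allows a ceiling, as a fraction of the starting material, and the plateau of the last three readings draws on it: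

ceiling = 80.0%, plateau = 15.1%

So target stands below what the reagent allows, and by this count the draw of reagent for target did not stop Tuesday's run. I take the plateau as the end of the catalyst, though these readings don't exclude an equilibrium. Two times then compare. The working life comes from the approach to the plateau, and the filling time is what the ceiling takes at the early pace, which I read from the first reading:

life = 31.1 h

filling time = 156 h

Their ratio, read from these scattered readings, is the reach 19.9%, the share of the ceiling that one charge of catalyst fills. My reckoning gives 15.9% of target for the asked flask, above the forecast's 15.2%. At 8.0 d the asked flask is past its working life, and by this reckoning 0.209% of its catalyst is still at work. By the same reckoning waiting promises 0.032 percentage points against the margin of 2 points, whereas fresh free catalyst starts a new life.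

The forecast gives 15.2% (14.6% to 15.8%), names west as best, and expects 15.5% after north-west and 26% after west: “I favour catalyst death.”

The flask gives 15.3%, with west best at 14 points added, 15.4% after north-west and 29.0% after west.

    reagent + catalyst intermediate B → spent catalyst B (k = 5.88 × 10⁻⁵ M⁻¹ s⁻¹, Ea = 88.0 kJ mol⁻¹)
    free catalyst → spent catalyst A (k = 6.48 × 10⁻⁶ s⁻¹, Ea = 113 kJ mol⁻¹)
    starting material + free catalyst ⇌ catalyst intermediate A (K = 2.00 M⁻¹, k = 1.51 M⁻¹ s⁻¹, Ea = 43.0 kJ mol⁻¹, ΔH = −74.0 kJ mol⁻¹)
    reagent + catalyst intermediate A → free catalyst + target (k = 0.157 M⁻¹ s⁻¹, Ea = 73.0 kJ mol⁻¹)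
    second substrate + free catalyst ⇌ catalyst intermediate B (K = 190 M⁻¹, k = 0.126 M⁻¹ s⁻¹, Ea = 64.0 kJ mol⁻¹, ΔH = −65.0 kJ mol⁻¹)
    reagent + catalyst intermediate B → free catalyst + second product (k = 0.0249 M⁻¹ s⁻¹, Ea = 83.0 kJ mol⁻¹)
    free catalyst + impurity → spent catalyst C (k = 28.7 M⁻¹ s⁻¹, Ea = 42.0 kJ mol⁻¹)
    (constants at 80 °C)

The half-life of starting material by its forward step alone is 0.85 h with the charges held, but 53 d at 192 h, longer than the further 8.0 d. Free catalyst then stands at 0.0669% of its charge. The found target is 19.1% of the ceiling, against the reach of 19.9%, which was read from this same flask's readings.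

In the neighbour flask with 0.60 M of reagent, 2.00 equiv, the ceiling becomes the whole starting material. If pace follows reagent and the life holds, the reach there is 39.9%; that neighbour computes to 32.7% of target.

The data are calculated from invented constants.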